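Everything rests on cutting ring A across C1–C6 and C2–C3. The contiguous C3(Br)–C4(Cl)–C5(Br)–C6(H) edge of ring A is carried in by 2,4-dibromo-3-chlorothiophene 1,1-dioxide, and the oxygenated carbons C1/C2 by a (Z)-1-acetoxy-2-aryloxyethene that already bears ring B. One thermal [4+2] cycloaddition with loss of SO2 forms both C–C bonds, closes ring A as a cis-5,6-dioxygenated cyclohexa-1,3-diene and delivers all three halogens in order, with the two oxygens already differentiated. The sulfone comes from a silyl-blocked lithiation sequence that leaves no regiochemical ambiguity; afterwards, deacetylation and oxidation of the dienol give a dienone that tautomerises to the phenol.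

Key step: step 8

Remark: 1 is taken as a catalogue compound (otherwise one NBS bromination of 3-chlorothiophene); compounds 14–17 are racemic and their SMILES show one enantiomer.

Step 1
Reactants: 1 2-bromo-3-chlorothiophene
Product: 3 (5-bromo-4-chlorothiophen-2-yl)trimethylsilane, via 5-lithio-2-bromo-3-chlorothiophene 2 (not isolated)
Conditions: LDA (1.05 equiv) added to 1 + TMSCl (1.2 equiv), THF, −78 °C
Reagents that add atoms: chlorotrimethylsilane, C[Si](C)(C)Cl
Why: LDA removes the only α-hydrogen (C5–H, the most acidic ring C–H) and the silyl chloride already present traps the thienyllithium before bromine can migrate (directed lithiation with in situ electrophilic quench).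

Step 2
Reactants: 3 (5-bromo-4-chlorothiophen-2-yl)trimethylsilane
Product: 6 (3,5-dibromo-4-chlorothiophen-2-yl)trimethylsilane, via 3-lithiated silylthiophene 4 (not isolated), via bromine-migrated 5-lithio isomer 5 (not isolated)
Conditions: LDA (1.1 equiv), THF, −78 → −40 °C; then BrCCl2CCl2Br, −78 °C → rt
Reagents that add atoms: 1,2-dibromo-1,1,2,2-tetrachloroethane, BrC(Cl)(Cl)C(Cl)(Cl)Br
Why: The single remaining ring hydrogen (flanked by Cl and SiMe3) is removed by LDA, and because the silyl group blocks the other α-position the base-catalysed halogen dance can only exchange Br and Li between C3 and C5, so both lithio isomers give the same dibromide on electrophilic bromination.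

Step 3
Reactants: 6 (3,5-dibromo-4-chlorothiophen-2-yl)trimethylsilane
Product: 7 2,4-dibromo-3-chlorothiophene
Conditions: TBAF (1.1 equiv, wet), THF, 0 °C
Reagents that add atoms: none
Why: Fluoride-induced protodesilylation of an α-silylthiophene, in which the departing thienyl anion is stabilised by sulfur and the ortho bromine and is protonated at once by water, leaving the C–Br and C–Cl bonds untouched.

Step 4
Reactants: 7 2,4-dibromo-3-chlorothiophene
Product: 8 2,4-dibromo-3-chlorothiophene 1,1-dioxide
Conditions: urea·H2O2, (CF3CO)2O, CH2Cl2/MeCN, 0 °C → rt; product kept cold and used promptly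
Reagents that add atoms: trifluoroperacetic acid (formed in the flask from trifluoroacetic anhydride and H2O2), OOC(=O)C(F)(F)F
Why: Electrophilic S-oxidation of an electron-poor halothiophene by a strong peracid, the sulfoxide being oxidised faster than the thiophene so the reaction should stop cleanly at the isolable trihalogenated sulfone.

Step 5
Reactants: 9 2,4-dibromophenol; 10 bromoacetaldehyde diethyl acetal
Product: 11 2,4-dibromo-1-(2,2-diethoxyethoxy)benzene
Conditions: K2CO3, KI (cat.), DMF, 110 °C
Reagents that add atoms: none
Why: Williamson ether synthesis (SN2 of the phenoxide on the primary bromide, iodide-assisted), with the acetal stable to base and the aryl bromides inert.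

Step 6
Reactants: 11 2,4-dibromo-1-(2,2-diethoxyethoxy)benzene
Product: 12 (2,4-dibromophenoxy)acetaldehyde
Conditions: 2 M HCl, THF, 50 °C; used crude
Reagents that add atoms: water, O
Why: Acid-catalysed acetal hydrolysis, the electron-poor dibromoaryl ring being too deactivated to cyclise onto the aldehyde under dilute acid.

Step 7
Reactants: 12 (2,4-dibromophenoxy)acetaldehyde
Product: 13 (Z)-2-(2,4-dibromophenoxy)ethenyl acetate
Conditions: Ac2O, Et3N, DMAP (cat.), CH2Cl2, 0 °C → rt; Z isomer isolated on silica
Reagents that add atoms: acetic anhydride, CC(=O)OC(C)=O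
Why: Soft enolisation of the α-aryloxy aldehyde and O-acetylation through the N-acetylpyridinium (enol ester formation) should give mainly the Z alkene, the cis arrangement of two vicinal oxygen substituents being the preferred geometry of 1,2-dioxygenated ethenes, and the minor E isomer is removed by chromatography.

Step 8
Reactants: 8 2,4-dibromo-3-chlorothiophene 1,1-dioxide; 13 (Z)-2-(2,4-dibromophenoxy)ethenyl acetate
Product: 15 cis-3,5-dibromo-4-chloro-6-(2,4-dibromophenoxy)cyclohexa-2,4-dien-1-yl acetate (racemic), via thiabicycloheptene dioxide adduct 14 (not isolated)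
Conditions: 13 (2 equiv), 8 added slowly, toluene, 90 °C, 2,6-di-tert-butyl-4-methylpyridine (0.2 equiv), BHT (cat.), argon sweep
Reagents that add atoms: none
Why: The electron-poor sulfone diene and the electron-rich 1,2-dioxygenated alkene should combine in an inverse-electron-demand [4+2] cycloaddition to the 7-thiabicyclo[2.2.1]hept-2-ene 7,7-dioxide 14, which loses SO2 by a thermally allowed retro-cheletropic reaction at the reaction temperature. The closest known reaction type is the benzannulation of polyhalogenated thiophene 1,1-dioxides with alkenes, including electron-rich ones, by cycloaddition and SO2 extrusion. Ring A is closed by the intermolecular cycloaddition itself, both new σ-bonds (C1–C6 and C2–C3 of ring A) forming suprafacially on the alkene before the sulfur bridge is excised to leave the cyclohexa-1,3-diene. The two new stereocentres (C1 and C6 of 15) are set cis to one another by stereospecific transfer of the Z geometry of 13; no absolute control is needed because both centres vanish on aromatisation, and endo/exo selectivity is irrelevant because either form of 14 gives the same diene. The selectivity required is regiochemical: aryloxy is a better π-donor than acetoxy, so the acetoxy-bearing carbon is the nucleophilic end of 13 and should bond first to the unsubstituted, least hindered sulfone terminus (C5–H), leaving the aryloxy carbon to close on the brominated terminus. The cis adduct has no hydrogen syn to the acetate, and the hindered pyridine and argon sweep remove acid and SO2, so thermal or acid-catalysed loss of acetic acid or of the phenol should be suppressed.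

Step 9
Reactants: 15 cis-3,5-dibromo-4-chloro-6-(2,4-dibromophenoxy)cyclohexa-2,4-dien-1-yl acetate
Product: 16 cis-3,5-dibromo-4-chloro-6-(2,4-dibromophenoxy)cyclohexa-2,4-dien-1-ol (racemic)
Conditions: DIBAL-H (2.2 equiv), CH2Cl2, −78 °C; MeOH then Rochelle salt work-up
Reagents that add atoms: none
Why: Reductive cleavage of the acetate by hydride at low temperature is neither basic nor acidic, so neither E2/E1cB loss of acetate nor ionisation of the dienyl C–O bonds should compete, and the vinyl halides, diaryl ether and both stereocentres are untouched.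

Step 10
Reactants: 16 cis-3,5-dibromo-4-chloro-6-(2,4-dibromophenoxy)cyclohexa-2,4-dien-1-ol
Product: 18 3,5-dibromo-4-chloro-2-(2,4-dibromophenoxy)phenol, via 6-aryloxycyclohexa-2,4-dienone 17 (not isolated)
Conditions: Dess–Martin periodinane (1.1 equiv), pyridine (3 equiv), CH2Cl2, 0 °C; aq. Na2S2O3, mildly acidic work-up
Reagents that add atoms: none
Why: Oxidation of the secondary allylic alcohol gives the cyclohexa-2,4-dienone that is the keto tautomer of the target, which enolises irreversibly to the aromatic phenol with both oxygens retained and both stereocentres erased.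

Compound list
1 | 2-bromo-3-chlorothiophene | Clc1ccsc1Br | starting material
2 | (5-bromo-4-chlorothiophen-2-yl)lithium | [Li]c1cc(Cl)c(Br)s1 | intermediate
3 | (5-bromo-4-chlorothiophen-2-yl)trimethylsilane | C[Si](C)(C)c1cc(Cl)c(Br)s1 | intermediate
4 | [5-bromo-4-chloro-2-(trimethylsilyl)thiophen-3-yl]lithium | C[Si](C)(C)c1sc(Br)c(Cl)c1[Li] | intermediate
5 | [4-bromo-3-chloro-5-(trimethylsilyl)thiophen-2-yl]lithium | C[Si](C)(C)c1sc([Li])c(Cl)c1Br | intermediate
6 | (3,5-dibromo-4-chlorothiophen-2-yl)trimethylsilane | C[Si](C)(C)c1sc(Br)c(Cl)c1Br | intermediate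
7 | 2,4-dibromo-3-chlorothiophene | Clc1c(Br)csc1Br | intermediate
8 | 2,4-dibromo-3-chlorothiophene 1,1-dioxide | O=S1(=O)C=C(Br)C(Cl)=C1Br | intermediate
9 | 2,4-dibromophenol | Oc1ccc(Br)cc1Br | starting material
10 | bromoacetaldehyde diethyl acetal | CCOC(CBr)OCC | starting material
11 | 2,4-dibromo-1-(2,2-diethoxyethoxy)benzene | CCOC(COc1ccc(Br)cc1Br)OCC | intermediate
12 | (2,4-dibromophenoxy)acetaldehyde | O=CCOc1ccc(Br)cc1Br | intermediate
13 | (Z)-2-(2,4-dibromophenoxy)ethenyl acetate | CC(=O)O/C=C\Oc1ccc(Br)cc1Br | intermediate
14 | 1,3-dibromo-2-chloro-6-(2,4-dibromophenoxy)-7,7-dioxo-7λ6-thiabicyclo[2.2.1]hept-2-en-5-yl acetate, 5,6-cis, racemic, endo/exo not defined | CC(=O)O[C@H]1[C@@H](Oc2ccc(Br)cc2Br)C2(Br)C(Cl)=C(Br)C1S2(=O)=O | intermediate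
15 | cis-3,5-dibromo-4-chloro-6-(2,4-dibromophenoxy)cyclohexa-2,4-dien-1-yl acetate, rac-(1R,6R) | CC(=O)O[C@@H]1C=C(Br)C(Cl)=C(Br)[C@@H]1Oc1ccc(Br)cc1Br | intermediate
16 | cis-3,5-dibromo-4-chloro-6-(2,4-dibromophenoxy)cyclohexa-2,4-dien-1-ol, rac-(1R,6R) | O[C@@H]1C=C(Br)C(Cl)=C(Br)[C@@H]1Oc1ccc(Br)cc1Br | intermediate
17 | 3,5-dibromo-4-chloro-6-(2,4-dibromophenoxy)cyclohexa-2,4-dien-1-one, racemic | O=C1C=C(Br)C(Cl)=C(Br)[C@@H]1Oc1ccc(Br)cc1Br | intermediate
18 | 3,5-dibromo-4-chloro-2-(2,4-dibromophenoxy)phenol | Oc1cc(Br)c(Cl)c(Br)c1Oc1ccc(Br)cc1Br | target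

Total step count: 10
Longest linear sequence: 7 steps (steps 1, 2, 3, 4, 8, 9, 10)

Steps most likely to fail

Step 8. The cycloaddition may take the opposite orientation, joining the aryloxy carbon to the unsubstituted terminus. The sulfone may also dimerise through its unsubstituted C=C bond faster than it meets the hindered alkene, or the diene may lose acetic acid at the reaction temperature. The fallback sets out from 9 and returns at 18, with ring A taken from an SNAr electrophile whose halogen pattern is fixed by classical directing effects. Purchased 3-fluoro-4-nitroaniline is dibrominated ortho to nitrogen (Br2, AcOH) to 2,6-dibromo-3-fluoro-4-nitroaniline F1. A Sandmeyer chlorination (t-BuONO, CuCl2, MeCN) then gives 1,3-dibromo-2-chloro-4-fluoro-5-nitrobenzene F2. Phenol 9 displaces the fluoride ortho to the nitro group (K2CO3, DMF) to give 1,3-dibromo-2-chloro-4-(2,4-dibromophenoxy)-5-nitrobenzene F3. Reduction with iron and NH4Cl gives 3,5-dibromo-4-chloro-2-(2,4-dibromophenoxy)aniline F4. This is diazotised (NaNO2, H2SO4, 0 °C) to 3,5-dibromo-4-chloro-2-(2,4-dibromophenoxy)benzenediazonium hydrogen sulfate F5 and hydrolysed (Cu2O, Cu(NO3)2, water) to 18.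

Step 10. Ionisation or dehydration of the dienol (loss of water or of 2,4-dibromophenol) may outrun alcohol oxidation during steps 9 and 10, aromatising ring A with one oxygen missing. The fallback sets out from 15 and returns at 18, replacing alcohol oxidation by C–H dehydrogenation of the ester. DDQ in toluene at 80 °C abstracts hydride from an oxygen-bearing sp3 carbon and the arenium ion loses a proton, giving 3,5-dibromo-4-chloro-2-(2,4-dibromophenoxy)phenyl acetate F6. Methanolysis (K2CO3, MeOH, rt) then frees 18.

Step 4. S-oxidation of the electron-poor thiophene may stall, and the sulfone may dimerise by Diels–Alder reaction through its unsubstituted α-position during reaction or isolation. The fallback sets out from 6 and returns at 8 by moving the oxidation in front of the desilylation. Silylthiophene 6, with a more electron-rich sulfur and both α-positions blocked, is oxidised (mCPBA, CH2Cl2, rt) to (3,5-dibromo-4-chloro-1,1-dioxidothiophen-2-yl)trimethylsilane F7, a storable sulfone that cannot dimerise through an unsubstituted C=C bond. Fluoride-induced protodesilylation of this α-silyl vinyl sulfone (TBAF buffered with AcOH, THF, −20 °C) then releases 8 immediately before the cycloaddition.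

Further compounds
F1 | step 8 | 2,6-dibromo-3-fluoro-4-nitroaniline | Nc1c(Br)cc([N+](=O)[O-])c(F)c1Br
F2 | step 8 | 1,3-dibromo-2-chloro-4-fluoro-5-nitrobenzene | [O-][N+](=O)c1cc(Br)c(Cl)c(Br)c1F
F3 | step 8 | 1,3-dibromo-2-chloro-4-(2,4-dibromophenoxy)-5-nitrobenzene | [O-][N+](=O)c1cc(Br)c(Cl)c(Br)c1Oc1ccc(Br)cc1Br
F4 | step 8 | 3,5-dibromo-4-chloro-2-(2,4-dibromophenoxy)aniline | Nc1cc(Br)c(Cl)c(Br)c1Oc1ccc(Br)cc1Br
F5 | step 8 | 3,5-dibromo-4-chloro-2-(2,4-dibromophenoxy)benzenediazonium hydrogen sulfate | N#[N+]c1cc(Br)c(Cl)c(Br)c1Oc1ccc(Br)cc1Br.OS(=O)(=O)[O-]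
F6 | step 10 | 3,5-dibromo-4-chloro-2-(2,4-dibromophenoxy)phenyl acetate | CC(=O)Oc1cc(Br)c(Cl)c(Br)c1Oc1ccc(Br)cc1Br
F7 | step 4 | (3,5-dibromo-4-chloro-1,1-dioxidothiophen-2-yl)trimethylsilane | C[Si](C)(C)C1=C(Br)C(Cl)=C(Br)S1(=O)=O
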